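**Retrosynthetic overview**

1. Target 19 comes from its 2'-O-benzyl ether 18 by hydrogenolysis.
2. The pyran ring of 18 (last ring formed) comes from spirodienone 17 by an acid-promoted 1,2-shift of C4 from C8a to C4a. The feature behind this: in ring A, O1 on C8a is para to the free 6-OH on C6, and C4 sits on the neighbouring C4a next to C5–H, which is the pattern a para-spiroether dienone leaves when its carbon arm moves one position.
3. The oxolane ring of 17 (O1–C8a bond) comes from phenol–alcohol 16 by iodine(III) dearomatisation.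
4. The C3–C4 bond and the C3 stereocentre come from an Evans alkylation of the ring-B arylacetyl oxazolidinone 7 with the ring-A benzylic bromide 12.
5. 7 is made from acetophenone 1 (Willgerodt–Kindler homologation); 12 is made from 2,3,4-trihydroxybenzaldehyde 8.

Key step: step 13

Remark: the stereocentre in the target SMILES is C3 and is read as (S). Spirodienone 17 is carried as both epimers at its spiro carbon, because step 13 turns that carbon into the planar C8a.

**Route**

Step 1
Reactants: 1 1-(2-hydroxy-3,4-dimethoxyphenyl)ethan-1-one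
Product: 2 1-[2-(benzyloxy)-3,4-dimethoxyphenyl]ethan-1-one
Conditions: BnBr, K2CO3, DMF, 60 °C
Reagents that add atoms: benzyl bromide, BrCc1ccccc1
Why: Williamson etherification; carbonate in DMF ionises the hydrogen-bonded ortho-acyl phenol, which is the only nucleophile in 1.

Step 2
Reactants: 2 1-[2-(benzyloxy)-3,4-dimethoxyphenyl]ethan-1-one
Product: 3 2-[2-(benzyloxy)-3,4-dimethoxyphenyl]-1-(morpholin-4-yl)ethane-1-thione
Conditions: S8, morpholine, 130 °C
Reagents that add atoms: morpholine, C1COCCN1; sulfur, S1SSSSSSS1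
Why: Willgerodt–Kindler reaction, which moves the oxidised carbon of an aryl methyl ketone to the chain end as a thioamide and leaves aryl ethers untouched.

Step 3
Reactants: 3 2-[2-(benzyloxy)-3,4-dimethoxyphenyl]-1-(morpholin-4-yl)ethane-1-thione
Product: 4 [2-(benzyloxy)-3,4-dimethoxyphenyl]acetic acid
Conditions: KOH, EtOH–H2O, reflux; then aq. HCl
Reagents that add atoms: potassium hydroxide, [K+].[OH-]; water, O
Why: basic hydrolysis of the thioamide to the carboxylate, under which benzyl and methyl aryl ethers are stable.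

Step 4
Reactants: 4 [2-(benzyloxy)-3,4-dimethoxyphenyl]acetic acid; 5 (4S)-4-benzyl-1,3-oxazolidin-2-one
Product: 7 (4S)-4-benzyl-3-{[2-(benzyloxy)-3,4-dimethoxyphenyl]acetyl}-1,3-oxazolidin-2-one, via mixed pivalic anhydride 6 (not isolated)
Conditions: PivCl, Et3N, THF, −20 °C; then LiCl, 5, −20 °C → rt
Reagents that add atoms: pivaloyl chloride, CC(C)(C)C(Cl)=O (its atoms enter intermediate 6 only)
Why: mixed-anhydride N-acylation of the oxazolidinone, in which the hindered pivaloyl carbonyl steers the nitrogen to the arylacetyl carbonyl and the auxiliary stereocentre is not touched.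

Step 5
Reactants: 8 2,3,4-trihydroxybenzaldehyde
Product: 9 4-(allyloxy)-2,3-dihydroxybenzaldehyde
Conditions: allyl bromide (1 equiv), NaHCO3, NaI (cat.), DMF, 40 °C, N2
Reagents that add atoms: allyl bromide, C=CCBr
Why: Williamson etherification under weak base; only the 4-OH, para to the formyl group and the most acidic, is ionised by hydrogen carbonate, while 2-OH is held in a hydrogen bond to the aldehyde and 3-OH is the least acidic.

Step 6
Reactants: 9 4-(allyloxy)-2,3-dihydroxybenzaldehyde
Product: 10 4-(allyloxy)-2,3-dimethoxybenzaldehyde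
Conditions: MeI, K2CO3, DMF, 50 °C
Reagents that add atoms: iodomethane, CI
Why: exhaustive Williamson methylation of the two remaining phenols, with the allyl ether and the aldehyde inert.

Step 7
Reactants: 10 4-(allyloxy)-2,3-dimethoxybenzaldehyde
Product: 11 [4-(allyloxy)-2,3-dimethoxyphenyl]methanol
Conditions: NaBH4, MeOH, 0 °C
Reagents that add atoms: none
Why: borohydride reduction of the aldehyde, the only reducible group present.

Step 8
Reactants: 11 [4-(allyloxy)-2,3-dimethoxyphenyl]methanol
Product: 12 1-(allyloxy)-4-(bromomethyl)-2,3-dimethoxybenzene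
Conditions: PBr3, Et2O, 0 °C; used at once without chromatography
Reagents that add atoms: phosphorus tribromide, BrP(Br)Br
Why: conversion of a benzylic alcohol to the bromide through its phosphite ester; the electron-rich bromide is made cold and used directly because it should not store well.

Step 9
Reactants: 7 (4S)-4-benzyl-3-{[2-(benzyloxy)-3,4-dimethoxyphenyl]acetyl}-1,3-oxazolidin-2-one; 12 1-(allyloxy)-4-(bromomethyl)-2,3-dimethoxybenzene
Product: 14 (4S)-4-benzyl-3-[(2S)-3-[4-(allyloxy)-2,3-dimethoxyphenyl]-2-[2-(benzyloxy)-3,4-dimethoxyphenyl]propanoyl]-1,3-oxazolidin-2-one, via sodium Z-enolate 13 (not isolated)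
Conditions: NaHMDS, THF, −78 °C; then 12, −78 → −40 °C
Reagents that add atoms: sodium bis(trimethylsilyl)amide, C[Si](C)(C)[N-][Si](C)(C)C.[Na+] (its sodium enters intermediate 13 only)
Why: Evans asymmetric alkylation; the sodium-chelated Z-enolate is attacked by the benzylic bromide on the face opposite the C4 benzyl group of the (S)-auxiliary, which sets the new centre (the future C3) as (S), and the minor diastereomer is removed at this stage.

Step 10
Reactants: 14 (4S)-4-benzyl-3-[(2S)-3-[4-(allyloxy)-2,3-dimethoxyphenyl]-2-[2-(benzyloxy)-3,4-dimethoxyphenyl]propanoyl]-1,3-oxazolidin-2-one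
Product: 15 (2S)-3-[4-(allyloxy)-2,3-dimethoxyphenyl]-2-[2-(benzyloxy)-3,4-dimethoxyphenyl]propan-1-ol
Conditions: LiBH4, H2O (1 equiv), Et2O, 0 °C
Reagents that add atoms: none
Why: reductive cleavage of the N-acyl oxazolidinone at the exocyclic carbonyl; the aldehyde stage is reduced faster than it can enolise, so the α-aryl centre should keep its configuration.

Step 11
Reactants: 15 (2S)-3-[4-(allyloxy)-2,3-dimethoxyphenyl]-2-[2-(benzyloxy)-3,4-dimethoxyphenyl]propan-1-ol
Product: 16 (2S)-2-[2-(benzyloxy)-3,4-dimethoxyphenyl]-3-(4-hydroxy-2,3-dimethoxyphenyl)propan-1-ol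
Conditions: Pd(PPh3)4 (5 mol %), morpholine, THF, rt
Reagents that add atoms: none
Why: Tsuji–Trost deallylation; Pd(0) ionises the aryl allyl ether to a π-allyl complex that morpholine captures, and the benzyl ether and the alcohol do not react.

Step 12
Reactants: 16 (2S)-2-[2-(benzyloxy)-3,4-dimethoxyphenyl]-3-(4-hydroxy-2,3-dimethoxyphenyl)propan-1-ol
Product: 17 (3S)-3-[2-(benzyloxy)-3,4-dimethoxyphenyl]-6,7-dimethoxy-1-oxaspiro[4.5]deca-6,9-dien-8-one (both epimers at the spiro carbon C5)
Conditions: PhI(OAc)2, (CF3)2CHOH, 0 °C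
Reagents that add atoms: none
Why: iodine(III) oxidative dearomatisation of a para-alkylphenol; the primary hydroxyl closes 5-exo onto the para carbon as iodobenzene leaves, and ring B should not compete because its only carbon within reach (C6') is its least activated position and its phenol is masked as the benzyl ether.

Step 13
Reactants: 17 (3S)-3-[2-(benzyloxy)-3,4-dimethoxyphenyl]-6,7-dimethoxy-1-oxaspiro[4.5]deca-6,9-dien-8-one
Product: 18 (3S)-3-[2-(benzyloxy)-3,4-dimethoxyphenyl]-7,8-dimethoxychroman-6-ol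
Conditions: BF3·OEt2 (0.3 equiv), CH2Cl2, −20 °C → rt
Reagents that add atoms: none
Why: Coordination of BF3 (or a proton) to the C8 carbonyl oxygen of 17 makes a hydroxypentadienyl cation with charge on C6 and C10, the two carbons flanking the spiro centre; the oxolane CH2 (future C4) then shifts with its bonding pair from the spiro carbon (future C8a) to C10 (future C4a), leaving a cation on C8a that O1 stabilises, and loss of the C4a proton restores the benzene ring with 6-OH free. The closest known reaction type is the dienone–phenol (quinol-type) rearrangement of para-spiroether dienones and of the corresponding spirolactones, which give 6-hydroxychromans and 6-hydroxydihydrocoumarins. The pyran ring is closed by ring expansion of the five-membered spiroether through a suprafacial 1,2-alkyl shift (C4–C4a made, C4–C8a broken), not by cyclisation of an open chain. No stereocentre is created: C3 lies outside the migrating bond and stays (S), and both spiro epimers converge because the spiro carbon becomes planar. The step needs carbon and not oxygen to migrate, and needs it to go to C10 and not to C6: the carbon shift is the one that leaves an oxygen-stabilised cation, a shift to the methoxy-bearing C6 gives a blocked cation that can only revert, and the shift to the hydrogen-bearing C10 is drained by aromatisation. Water is excluded so that the vinylogous ester (C6-OMe conjugated to C8=O) is not hydrolysed, and the low temperature and substoichiometric Lewis acid should spare the 2'-benzyl ether.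

Step 14
Reactants: 18 (3S)-3-[2-(benzyloxy)-3,4-dimethoxyphenyl]-7,8-dimethoxychroman-6-ol
Product: 19 (3S)-3-(2-hydroxy-3,4-dimethoxyphenyl)-7,8-dimethoxychroman-6-ol
Conditions: H2 (1 atm), 10% Pd/C, EtOAc, rt
Reagents that add atoms: none
Why: hydrogenolysis of the benzyl ether, which leaves the aryl methyl ethers, the chroman and the C3 stereocentre untouched.

**Compound list**

1 | 1-(2-hydroxy-3,4-dimethoxyphenyl)ethan-1-one | CC(=O)c1ccc(OC)c(OC)c1O | starting material
2 | 1-[2-(benzyloxy)-3,4-dimethoxyphenyl]ethan-1-one | CC(=O)c1ccc(OC)c(OC)c1OCc1ccccc1 | intermediate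
3 | 2-[2-(benzyloxy)-3,4-dimethoxyphenyl]-1-(morpholin-4-yl)ethane-1-thione | S=C(Cc1ccc(OC)c(OC)c1OCc1ccccc1)N1CCOCC1 | intermediate
4 | [2-(benzyloxy)-3,4-dimethoxyphenyl]acetic acid | OC(=O)Cc1ccc(OC)c(OC)c1OCc1ccccc1 | intermediate
5 | (4S)-4-benzyl-1,3-oxazolidin-2-one | O=C1N[C@@H](Cc2ccccc2)CO1 | starting material
6 | [2-(benzyloxy)-3,4-dimethoxyphenyl]acetic pivalic anhydride | CC(C)(C)C(=O)OC(=O)Cc1ccc(OC)c(OC)c1OCc1ccccc1 | intermediate
7 | (4S)-4-benzyl-3-{[2-(benzyloxy)-3,4-dimethoxyphenyl]acetyl}-1,3-oxazolidin-2-one | O=C(Cc1ccc(OC)c(OC)c1OCc1ccccc1)N1C(=O)OC[C@@H]1Cc1ccccc1 | intermediate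
8 | 2,3,4-trihydroxybenzaldehyde | O=Cc1ccc(O)c(O)c1O | starting material
9 | 4-(allyloxy)-2,3-dihydroxybenzaldehyde | O=Cc1ccc(OCC=C)c(O)c1O | intermediate
10 | 4-(allyloxy)-2,3-dimethoxybenzaldehyde | O=Cc1ccc(OCC=C)c(OC)c1OC | intermediate
11 | [4-(allyloxy)-2,3-dimethoxyphenyl]methanol | OCc1ccc(OCC=C)c(OC)c1OC | intermediate
12 | 1-(allyloxy)-4-(bromomethyl)-2,3-dimethoxybenzene | BrCc1ccc(OCC=C)c(OC)c1OC | intermediate
13 | sodium Z-enolate of imide 7 | [Na+].[O-]/C(=C\c1ccc(OC)c(OC)c1OCc1ccccc1)N1C(=O)OC[C@@H]1Cc1ccccc1 | intermediate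
14 | (4S)-4-benzyl-3-[(2S)-3-[4-(allyloxy)-2,3-dimethoxyphenyl]-2-[2-(benzyloxy)-3,4-dimethoxyphenyl]propanoyl]-1,3-oxazolidin-2-one | O=C([C@@H](Cc1ccc(OCC=C)c(OC)c1OC)c1ccc(OC)c(OC)c1OCc1ccccc1)N1C(=O)OC[C@@H]1Cc1ccccc1 | intermediate
15 | (2S)-3-[4-(allyloxy)-2,3-dimethoxyphenyl]-2-[2-(benzyloxy)-3,4-dimethoxyphenyl]propan-1-ol | OC[C@@H](Cc1ccc(OCC=C)c(OC)c1OC)c1ccc(OC)c(OC)c1OCc1ccccc1 | intermediate
16 | (2S)-2-[2-(benzyloxy)-3,4-dimethoxyphenyl]-3-(4-hydroxy-2,3-dimethoxyphenyl)propan-1-ol | OC[C@@H](Cc1ccc(O)c(OC)c1OC)c1ccc(OC)c(OC)c1OCc1ccccc1 | intermediate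
17 | (3S)-3-[2-(benzyloxy)-3,4-dimethoxyphenyl]-6,7-dimethoxy-1-oxaspiro[4.5]deca-6,9-dien-8-one, both C5 epimers | COC1=C(OC)C2(C=CC1=O)C[C@H](CO2)c1ccc(OC)c(OC)c1OCc1ccccc1 | intermediate
18 | (3S)-3-[2-(benzyloxy)-3,4-dimethoxyphenyl]-7,8-dimethoxychroman-6-ol | COc1ccc([C@H]2COc3c(cc(O)c(OC)c3OC)C2)c(OCc2ccccc2)c1OC | intermediate
19 | (3S)-3-(2-hydroxy-3,4-dimethoxyphenyl)-7,8-dimethoxychroman-6-ol | COc1ccc([C@H]2COc3c(cc(O)c(OC)c3OC)C2)c(O)c1OC | target

**Step count**

Total: 14 steps. Longest linear sequence: 10 steps (steps 1–4 and 9–14; the ring-A branch, steps 5–8 and 9–14, is equally long).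

**Steps most likely to fail**

1. Step 13. The dienyl cation may be diverted before the wanted shift: reversible migration toward the methoxy-bearing carbon followed by loss of methanol, ionisation of the spiro C–O bond, capture of the cation by ring B, or acid cleavage of the benzyl ether with re-alkylation of the rings. The fallback gives up the dearomatisation and closes O1–C2 by etherification of a hydroquinone; it sets out from aldehyde 10 and imide 7 and returns at 18. Dakin oxidation of 10 (H2O2, cat. H2SO4, MeOH) should give 4-(allyloxy)-2,3-dimethoxyphenol F1. Magnesium-mediated ortho-formylation (MgCl2, Et3N, paraformaldehyde, MeCN, reflux) at its only free ortho position should give 5-(allyloxy)-2-hydroxy-3,4-dimethoxybenzaldehyde F2. Allylation (allyl bromide, K2CO3, DMF) should give 2,5-bis(allyloxy)-3,4-dimethoxybenzaldehyde F3, NaBH4 the benzylic alcohol [2,5-bis(allyloxy)-3,4-dimethoxyphenyl]methanol F4, and PBr3 the 2,5-bis(allyloxy)-3,4-dimethoxybenzyl bromide F5. Alkylation of the sodium enolate of 7 with F5, as in step 9, should give the (2S)-imide F6, and LiBH4 the (2S)-alcohol F7. Pd(PPh3)4 and morpholine remove both allyl groups to give the hydroquinone alcohol F8. Mitsunobu etherification (PPh3, DIAD, THF, high dilution) then closes the pyran ring, because only the hydroxyl ortho to the side chain can reach C2, and gives 18 with 6-OH free.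

2. Step 12. The oxidised phenol may be captured by acetate or solvent, or at the methoxy-bearing ortho carbon, before the weakly nucleophilic primary hydroxyl closes the ring, and the dienone may be oxidised further. The fallback uses a carboxylate as the internal nucleophile and removes the extra carbonyl after ring expansion; it sets out from imide 14 and returns at 18. LiOH/H2O2 (THF–H2O, 0 °C) should cleave 14 to the (2S)-propanoic acid F9, and Pd(PPh3)4 with morpholine should give the phenol acid F10. PhI(OAc)2 in MeCN should give the spirolactone F11, a cyclisation that is reliable for 3-(4-hydroxyphenyl)propanoic acids. BF3·OEt2 in CH2Cl2 should bring about the same C4 shift and give the 6-hydroxydihydrocoumarin F12, which is kept away from base because its C3–H is acidic. DIBAL-H (CH2Cl2, −78 °C) should give the lactol F13, and Et3SiH with BF3·OEt2 (CH2Cl2, −78 → 0 °C) should reduce the lactol to 18.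

3. Step 9. The electron-rich benzylic bromide may decompose or alkylate itself under the basic conditions, the hindered and stabilised arylacetyl enolate may react incompletely, and the acidic α-aryl centre may epimerise during work-up. The fallback forms the C3–C4 bond by an aldol reaction with the stable aldehyde and then removes the benzylic oxygen; it sets out from acid 4 and aldehyde 10 and returns at 15. Acid 4 is coupled (PivCl, Et3N, LiCl) with commercial (4R)-4-benzyl-1,3-oxazolidin-2-one to give the (4R)-imide F14. The enantiomeric auxiliary is needed because the non-chelated boron enolate reacts on the face opposite to that used by the chelated sodium enolate. Boron aldol reaction (Bu2BOTf, i-Pr2NEt, CH2Cl2, −78 → 0 °C) with 10 should give the syn-aldol F15. Ionic deoxygenation (Et3SiH, TFA, CH2Cl2, 0 °C) of its doubly activated benzylic alcohol should give the (2S)-imide F16, and LiBH4 then gives 15.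

**Further compounds**

F1 | step 13 | 4-(allyloxy)-2,3-dimethoxyphenol | Oc1ccc(OCC=C)c(OC)c1OC
F2 | step 13 | 5-(allyloxy)-2-hydroxy-3,4-dimethoxybenzaldehyde | O=Cc1cc(OCC=C)c(OC)c(OC)c1O
F3 | step 13 | 2,5-bis(allyloxy)-3,4-dimethoxybenzaldehyde | O=Cc1cc(OCC=C)c(OC)c(OC)c1OCC=C
F4 | step 13 | [2,5-bis(allyloxy)-3,4-dimethoxyphenyl]methanol | OCc1cc(OCC=C)c(OC)c(OC)c1OCC=C
F5 | step 13 | 2,5-bis(allyloxy)-3,4-dimethoxybenzyl bromide | BrCc1cc(OCC=C)c(OC)c(OC)c1OCC=C
F6 | step 13 | (4S)-4-benzyl-3-[(2S)-3-[2,5-bis(allyloxy)-3,4-dimethoxyphenyl]-2-[2-(benzyloxy)-3,4-dimethoxyphenyl]propanoyl]-1,3-oxazolidin-2-one | O=C([C@@H](Cc1cc(OCC=C)c(OC)c(OC)c1OCC=C)c1ccc(OC)c(OC)c1OCc1ccccc1)N1C(=O)OC[C@@H]1Cc1ccccc1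
F7 | step 13 | (2S)-3-[2,5-bis(allyloxy)-3,4-dimethoxyphenyl]-2-[2-(benzyloxy)-3,4-dimethoxyphenyl]propan-1-ol | OC[C@@H](Cc1cc(OCC=C)c(OC)c(OC)c1OCC=C)c1ccc(OC)c(OC)c1OCc1ccccc1
F8 | step 13 | 2-[(2S)-2-[2-(benzyloxy)-3,4-dimethoxyphenyl]-3-hydroxypropyl]-5,6-dimethoxybenzene-1,4-diol | OC[C@@H](Cc1cc(O)c(OC)c(OC)c1O)c1ccc(OC)c(OC)c1OCc1ccccc1
F9 | step 12 | (2S)-3-[4-(allyloxy)-2,3-dimethoxyphenyl]-2-[2-(benzyloxy)-3,4-dimethoxyphenyl]propanoic acid | OC(=O)[C@@H](Cc1ccc(OCC=C)c(OC)c1OC)c1ccc(OC)c(OC)c1OCc1ccccc1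
F10 | step 12 | (2S)-2-[2-(benzyloxy)-3,4-dimethoxyphenyl]-3-(4-hydroxy-2,3-dimethoxyphenyl)propanoic acid | OC(=O)[C@@H](Cc1ccc(O)c(OC)c1OC)c1ccc(OC)c(OC)c1OCc1ccccc1
F11 | step 12 | (3S)-3-[2-(benzyloxy)-3,4-dimethoxyphenyl]-6,7-dimethoxy-1-oxaspiro[4.5]deca-6,9-diene-2,8-dione, both C5 epimers | COC1=C(OC)C2(C=CC1=O)C[C@H](C(=O)O2)c1ccc(OC)c(OC)c1OCc1ccccc1
F12 | step 12 | (3S)-3-[2-(benzyloxy)-3,4-dimethoxyphenyl]-6-hydroxy-7,8-dimethoxychroman-2-one | COc1ccc([C@H]2C(=O)Oc3c(cc(O)c(OC)c3OC)C2)c(OCc2ccccc2)c1OC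
F13 | step 12 | (3S)-3-[2-(benzyloxy)-3,4-dimethoxyphenyl]-7,8-dimethoxychromane-2,6-diol, both C2 epimers | COc1ccc([C@H]2C(O)Oc3c(cc(O)c(OC)c3OC)C2)c(OCc2ccccc2)c1OC
F14 | step 9 | (4R)-4-benzyl-3-{[2-(benzyloxy)-3,4-dimethoxyphenyl]acetyl}-1,3-oxazolidin-2-one | O=C(Cc1ccc(OC)c(OC)c1OCc1ccccc1)N1C(=O)OC[C@H]1Cc1ccccc1
F15 | step 9 | (4R)-4-benzyl-3-[(2R,3R)-3-[4-(allyloxy)-2,3-dimethoxyphenyl]-2-[2-(benzyloxy)-3,4-dimethoxyphenyl]-3-hydroxypropanoyl]-1,3-oxazolidin-2-one | O=C([C@@H]([C@@H](O)c1ccc(OCC=C)c(OC)c1OC)c1ccc(OC)c(OC)c1OCc1ccccc1)N1C(=O)OC[C@H]1Cc1ccccc1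
F16 | step 9 | (4R)-4-benzyl-3-[(2S)-3-[4-(allyloxy)-2,3-dimethoxyphenyl]-2-[2-(benzyloxy)-3,4-dimethoxyphenyl]propanoyl]-1,3-oxazolidin-2-one | O=C([C@@H](Cc1ccc(OCC=C)c(OC)c1OC)c1ccc(OC)c(OC)c1OCc1ccccc1)N1C(=O)OC[C@H]1Cc1ccccc1
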